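**Strategy.** The isoflavone is disconnected at the bond between C3 of the pyran-4-one ring and C1′ of the resorcinol ring. One Suzuki–Miyaura coupling forms this bond between two finished halves, 7-benzyloxy-3-chloro-5-hydroxy-6-(3-hydroxy-3-methylbutyl)chromone and 2,4-bis(benzyloxy)phenylboronic acid, so that only hydrogenolysis remains. The step exploits C3 as the α-carbon of the pyranone enone (C2=C3–C4=O): its chlorine is installed when an enaminone closes the ring, is activated for oxidative addition, and yet survives the earlier coupling at a C6 iodide, which the chelated 5-OH places on the benzo ring and which brings in the side chain.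

Key step: step 5

Remark: the target has no stereocentre and no stereogenic double bond, so it is a single achiral compound and no stereocontrol is needed; the name is read as the structure drawn (luteone hydrate).

**Step 1**
Reactants: 1 1-[2,4-bis(benzyloxy)-6-hydroxyphenyl]ethan-1-one
Product: 3 5,7-bis(benzyloxy)-3-chloro-4H-chromen-4-one, via enaminone 2 (not isolated)
Conditions: DMF-DMA, toluene, 95 °C; concentrate; then NCS (1.1 equiv), CH2Cl2, 0 °C to rt
Reagents that add atoms: N,N-dimethylformamide dimethyl acetal, COC(OC)N(C)C; N-chlorosuccinimide, O=C1CCC(=O)N1Cl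
Why: Condensation of the acetyl group with DMF-DMA gives the (E)-enaminone, whose nucleophilic α-carbon is chlorinated by NCS and whose single free phenol then closes the pyranone ring with loss of dimethylamine (halocyclisation of an o-hydroxyaryl enaminone, the chloro variant of the iodine-mediated 3-halochromone synthesis).

**Step 2**
Reactants: 3 5,7-bis(benzyloxy)-3-chloro-4H-chromen-4-one
Product: 4 7-(benzyloxy)-3-chloro-5-hydroxy-4H-chromen-4-one
Conditions: BCl3 (1.2 equiv), CH2Cl2, −78 °C; aqueous work-up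
Reagents that add atoms: none
Why: In this chelation-controlled Lewis-acid ether cleavage, BCl3 binds between the C4 carbonyl and the peri 5-benzyloxy oxygen, so only that benzyl ether should be cleaved at low temperature while the 7-benzyl ether and the C3–Cl bond remain.

**Step 3**
Reactants: 4 7-(benzyloxy)-3-chloro-5-hydroxy-4H-chromen-4-one
Product: 5 7-(benzyloxy)-3-chloro-5-hydroxy-6-iodo-4H-chromen-4-one
Conditions: BnMe3N·ICl2 (1.1 equiv), CaCO3, CH2Cl2/MeOH, rt
Reagents that add atoms: benzyltrimethylammonium dichloroiodate, C[N+](C)(C)Cc1ccccc1.Cl[I-]Cl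
Why: In this electrophilic aromatic iodination, with O7 blocked and the 5-OH free and chelated to C4=O, the reagent should attack C6 (ortho to the free hydroxyl) and not C8, as in the ortho-iodination of 5-hydroxy-7-alkoxyflavones, while CaCO3 buffers the HCl formed.

**Step 4**
Reactants: 5 7-(benzyloxy)-3-chloro-5-hydroxy-6-iodo-4H-chromen-4-one; 6 2-methylbut-3-en-2-ol; 7 9-borabicyclo[3.3.1]nonane
Product: 9 7-(benzyloxy)-3-chloro-5-hydroxy-6-(3-hydroxy-3-methylbutyl)-4H-chromen-4-one, via B-alkyl-9-BBN borane 8 (not isolated)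
Conditions: 6 (1.6 equiv), 7 (1.5 equiv), THF, 0 °C to rt; then 5, Pd(dppf)Cl2·CH2Cl2 (10 mol%), AsPh3 (10 mol%), aq. K3PO4 (3 equiv), DMF, 50 °C
Reagents that add atoms: none
Why: In this B-alkyl Suzuki–Miyaura coupling, anti-Markovnikov hydroboration of the terminal alkene with 9-BBN (the tertiary alcohol reacts only slowly) gives the primary alkylborane, which couples at the C6–I bond while the C3–Cl bond, much slower in oxidative addition with this catalyst, stays untouched and the side chain arrives at its final oxidation level.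

**Step 5**
Reactants: 9 7-(benzyloxy)-3-chloro-5-hydroxy-6-(3-hydroxy-3-methylbutyl)-4H-chromen-4-one; 10 [2,4-bis(benzyloxy)phenyl]boronic acid
Product: 11 7-(benzyloxy)-3-[2,4-bis(benzyloxy)phenyl]-5-hydroxy-6-(3-hydroxy-3-methylbutyl)-4H-chromen-4-one
Conditions: 10 (1.5 equiv), Pd(OAc)2 (5 mol%), SPhos (10 mol%), K3PO4 (3 equiv), toluene/H2O 10:1, 80 °C
Reagents that add atoms: none
Why: Suzuki–Miyaura cross-coupling in which Pd(0)/SPhos adds oxidatively to the C3–Cl bond of 9, activated as the α-halogen of the pyranone enone (C2=C3–C4=O), the phosphate-activated boronate of 10 transmetalates, and reductive elimination forms the C3–C1′ bond. The closest known reaction type is the coupling of 3-halochromones with arylboronic acids to give isoflavones, combined with the use of dialkylbiarylphosphine ligands for alkenyl chlorides. No ring is closed and no stereocentre is formed. The step needs reaction at C3 without opening of the base-sensitive pyranone ring: C3–Cl is the only carbon–halogen bond left because the C6 iodide was consumed in step 4, and the 5-OH, deprotonated by phosphate and chelated to C4=O, lowers the electrophilicity of C2 towards hydroxide. The free tertiary alcohol and the benzyl ethers are inert, and the excess of 10 covers protodeboronation of the electron-rich boronic acid.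

**Step 6**
Reactants: 11 7-(benzyloxy)-3-[2,4-bis(benzyloxy)phenyl]-5-hydroxy-6-(3-hydroxy-3-methylbutyl)-4H-chromen-4-one
Product: 12 3-(2,4-dihydroxyphenyl)-5,7-dihydroxy-6-(3-hydroxy-3-methylbutyl)-4H-chromen-4-one
Conditions: H2 (1 atm), 10% Pd/C, EtOAc/MeOH, rt
Reagents that add atoms: none
Why: Catalytic hydrogenolysis of the three benzyl ethers under mild conditions should free the 7-, 2′- and 4′-hydroxyl groups while the tertiary non-benzylic alcohol and, with monitoring of hydrogen uptake, the trisubstituted C2=C3 bond of the isoflavone are retained.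

**Compound list**
1 | 1-[2,4-bis(benzyloxy)-6-hydroxyphenyl]ethan-1-one | CC(=O)c1c(O)cc(OCc2ccccc2)cc1OCc1ccccc1 | starting material
2 | (2E)-1-[2,4-bis(benzyloxy)-6-hydroxyphenyl]-3-(dimethylamino)prop-2-en-1-one | CN(C)/C=C/C(=O)c1c(O)cc(OCc2ccccc2)cc1OCc1ccccc1 | intermediate
3 | 5,7-bis(benzyloxy)-3-chloro-4H-chromen-4-one | O=c1c(Cl)coc2cc(OCc3ccccc3)cc(OCc3ccccc3)c12 | intermediate
4 | 7-(benzyloxy)-3-chloro-5-hydroxy-4H-chromen-4-one | O=c1c(Cl)coc2cc(OCc3ccccc3)cc(O)c12 | intermediate
5 | 7-(benzyloxy)-3-chloro-5-hydroxy-6-iodo-4H-chromen-4-one | O=c1c(Cl)coc2cc(OCc3ccccc3)c(I)c(O)c12 | intermediate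
6 | 2-methylbut-3-en-2-ol | C=CC(C)(C)O | starting material
7 | 9-borabicyclo[3.3.1]nonane (9-BBN, used as its commercial dimer or THF solution) | B1C2CCCC1CCC2 | starting material
8 | 4-(9-borabicyclo[3.3.1]nonan-9-yl)-2-methylbutan-2-ol | CC(C)(O)CCB1C2CCCC1CCC2 | intermediate
9 | 7-(benzyloxy)-3-chloro-5-hydroxy-6-(3-hydroxy-3-methylbutyl)-4H-chromen-4-one | CC(C)(O)CCc1c(OCc2ccccc2)cc2occ(Cl)c(=O)c2c1O | intermediate
10 | [2,4-bis(benzyloxy)phenyl]boronic acid | OB(O)c1ccc(OCc2ccccc2)cc1OCc1ccccc1 | starting material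
11 | 7-(benzyloxy)-3-[2,4-bis(benzyloxy)phenyl]-5-hydroxy-6-(3-hydroxy-3-methylbutyl)-4H-chromen-4-one | CC(C)(O)CCc1c(OCc2ccccc2)cc2occ(-c3ccc(OCc4ccccc4)cc3OCc3ccccc3)c(=O)c2c1O | intermediate
12 | 3-(2,4-dihydroxyphenyl)-5,7-dihydroxy-6-(3-hydroxy-3-methylbutyl)-4H-chromen-4-one | CC(C)(O)CCc1c(O)cc2occ(-c3ccc(O)cc3O)c(=O)c2c1O | target

**Total step count:** 6
**Longest linear sequence:** 6 steps (1 → 3 → 4 → 5 → 9 → 11 → 12)

**Steps most likely to fail**

1. Step 5 (key coupling). Oxidative addition into the C3–Cl bond may be slow, so that base-induced opening of the pyranone ring or protodeboronation of the electron-rich boronic acid outruns the coupling. The fallback sets out from 1 and comes back at 11. It reverses the order of the two couplings and relies on the reactivity difference between two iodides in place of the chlorine/iodine pair. Enaminone 2 is cyclised with I2 in CHCl3/MeOH to 5,7-bis(benzyloxy)-3-iodo-4H-chromen-4-one F1. BCl3 at −78 °C then gives 7-(benzyloxy)-5-hydroxy-3-iodo-4H-chromen-4-one F2, and iodination as in step 3 gives 7-(benzyloxy)-5-hydroxy-3,6-diiodo-4H-chromen-4-one F3. Coupling with 10 under Pd(PPh3)4/Na2CO3 in DME/H2O at 60 °C should take place only at the activated C3 iodide, because the C6 iodide is flanked by two oxygen substituents and sits next to a phenoxide. This gives 7-(benzyloxy)-3-[2,4-bis(benzyloxy)phenyl]-5-hydroxy-6-iodo-4H-chromen-4-one F4, and B-alkyl coupling of F4 with borane 8 under the conditions of step 4 gives 11.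

2. Step 4. Transmetalation and reductive elimination at the doubly ortho-substituted, phenoxide-bearing C6 iodide may be sluggish, leading to protodeiodination or to slow attack of aqueous base on the chlorochromone. The fallback sets out from 5 and comes back at 12. It brings in the carbon chain as an alkyne and leaves its saturation to the last step. Sonogashira coupling of 5 with 2-methylbut-3-yn-2-ol (Pd(PPh3)2Cl2, CuI, Et3N, DMF, rt), which leaves the C3–Cl bond alone, gives 7-(benzyloxy)-3-chloro-5-hydroxy-6-(3-hydroxy-3-methylbut-1-yn-1-yl)-4H-chromen-4-one F5. Coupling with 10 under the conditions of step 5 gives 7-(benzyloxy)-3-[2,4-bis(benzyloxy)phenyl]-5-hydroxy-6-(3-hydroxy-3-methylbut-1-yn-1-yl)-4H-chromen-4-one F6. Hydrogenation over Pd/C then saturates the triple bond and cleaves the benzyl ethers in one operation to give 12.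

3. Step 3. Iodination may occur at C8 (para to the 5-OH) or twice, instead of only ortho at C6. The fallback sets out from 4 and comes back at 9. It delivers the side chain from O5 by an aromatic Claisen rearrangement, which can only reach C6 because the other ortho position is the ring-fusion carbon C4a. O-alkylation of 4 with 3-chloro-3-methylbut-1-yne (CuCl2 cat., DBU, MeCN, 0 °C) gives 7-(benzyloxy)-3-chloro-5-[(2-methylbut-3-yn-2-yl)oxy]-4H-chromen-4-one F7. Semihydrogenation over Lindlar catalyst gives 7-(benzyloxy)-3-chloro-5-[(2-methylbut-3-en-2-yl)oxy]-4H-chromen-4-one F8. Heating in toluene should bring about the [3,3] shift and give 7-(benzyloxy)-3-chloro-5-hydroxy-6-(3-methylbut-2-en-1-yl)-4H-chromen-4-one F9. Mukaiyama hydration (Co(acac)2, PhSiH3, O2, THF/i-PrOH) then adds water in the Markovnikov sense to give 9.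

**Further compounds**
F1 | step 5 | 5,7-bis(benzyloxy)-3-iodo-4H-chromen-4-one | O=c1c(I)coc2cc(OCc3ccccc3)cc(OCc3ccccc3)c12
F2 | step 5 | 7-(benzyloxy)-5-hydroxy-3-iodo-4H-chromen-4-one | O=c1c(I)coc2cc(OCc3ccccc3)cc(O)c12
F3 | step 5 | 7-(benzyloxy)-5-hydroxy-3,6-diiodo-4H-chromen-4-one | O=c1c(I)coc2cc(OCc3ccccc3)c(I)c(O)c12
F4 | step 5 | 7-(benzyloxy)-3-[2,4-bis(benzyloxy)phenyl]-5-hydroxy-6-iodo-4H-chromen-4-one | O=c1c(-c2ccc(OCc3ccccc3)cc2OCc2ccccc2)coc2cc(OCc3ccccc3)c(I)c(O)c12
F5 | step 4 | 7-(benzyloxy)-3-chloro-5-hydroxy-6-(3-hydroxy-3-methylbut-1-yn-1-yl)-4H-chromen-4-one | CC(C)(O)C#Cc1c(OCc2ccccc2)cc2occ(Cl)c(=O)c2c1O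
F6 | step 4 | 7-(benzyloxy)-3-[2,4-bis(benzyloxy)phenyl]-5-hydroxy-6-(3-hydroxy-3-methylbut-1-yn-1-yl)-4H-chromen-4-one | CC(C)(O)C#Cc1c(OCc2ccccc2)cc2occ(-c3ccc(OCc4ccccc4)cc3OCc3ccccc3)c(=O)c2c1O
F7 | step 3 | 7-(benzyloxy)-3-chloro-5-[(2-methylbut-3-yn-2-yl)oxy]-4H-chromen-4-one | C#CC(C)(C)Oc1cc(OCc2ccccc2)cc2occ(Cl)c(=O)c12
F8 | step 3 | 7-(benzyloxy)-3-chloro-5-[(2-methylbut-3-en-2-yl)oxy]-4H-chromen-4-one | C=CC(C)(C)Oc1cc(OCc2ccccc2)cc2occ(Cl)c(=O)c12
F9 | step 3 | 7-(benzyloxy)-3-chloro-5-hydroxy-6-(3-methylbut-2-en-1-yl)-4H-chromen-4-one | CC(C)=CCc1c(OCc2ccccc2)cc2occ(Cl)c(=O)c2c1O
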